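**Plan**
- Numbering (eremophilane type): ring A = C1–C5 and C10, ring B = C5–C10; C3 bears the angelate, C4 and C5 the methyls, C7 the isopropenyl group, C8 the ketone, C9 the second ester; β is the face of the C5 methyl.
- Retrosynthesis: cut the two ester C–O bonds, then the C9–OH bond (enolate hydroxylation of the C8 ketone), move the ketone from C8 back to C9 (1,2-transposition through the C9 enol triflate), cut C7–isopropenyl (cuprate on the 7-en-9-one), and last open ring A at C2–C3 and C4–C5.
- Enabling feature: in ring A the edge C3(O)–C4(Me) is a two-carbon unit between C2 and quaternary C5, and C9, the oxygenated carbon on C10, can be a ketone. C2=C1–C10(C9=O)=C5 is then an electron-poor 2-acyl diene and C3=C4 an (E)-propenyl ether, matched in polarity (enol ether carbon C4 to enone β-carbon C5).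
- Forward: ring B is bought as 3-methylcyclohexenone, ring A is closed onto it by one [4+2] (step 5), then ring B is worked up (C10–H, C7, C8/C9) and the two esters go on last.
- Stereochemistry: C3, C4, C5 and the absolute sense come from the E enol ether, the endo-alkoxy transition state and the (S)-1-arylethyl auxiliary; C10, C7 and C9 are then set by the angular C5 methyl (reagents enter on the α face, substituents end equatorial).

Key step: step 5

Assumption: the 1-(2,4,6-triisopropylphenyl)ethyl enol ether reacts through its s-trans conformer with the carbinol C–H in the enol ether plane, so that the aryl ring blocks one face and the (S)-alcohol leads to the (3R,4R,5R) adduct; (S)-1-(2,4,6-triisopropylphenyl)ethanol and (E)-3-methylpent-2-enoic acid are taken as purchasable.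

**Route**

Step 1
Reactants: 1 3-methylcyclohex-2-en-1-one
Product: 2 2-iodo-3-methylcyclohex-2-en-1-one
Conditions: I2, pyridine/CH2Cl2 (1:1), 0 °C to rt
Reagents that add atoms: iodine, II
Why: α-Iodination of an enone by pyridine conjugate addition, iodination of the enolate and elimination (Baylis–Hillman-type sequence) should give the 2-iodo enone.

Step 2
Reactants: 2 2-iodo-3-methylcyclohex-2-en-1-one; 3 tributyl(vinyl)stannane
Product: 4 3-methyl-2-vinylcyclohex-2-en-1-one
Conditions: PdCl2(PhCN)2 (5 mol %), AsPh3 (10 mol %), CuI (10 mol %), NMP, 60 °C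
Reagents that add atoms: none
Why: Stille coupling of an α-iodo enone with a vinylstannane is a standard entry to 2-vinyl enones.

Step 3
Reactants: 5 (S)-1-(2,4,6-triisopropylphenyl)ethanol; 6 allyl bromide
Product: 7 (S)-1-(2,4,6-triisopropylphenyl)ethyl allyl ether
Conditions: KH, THF, 0 °C; then 6, rt
Reagents that add atoms: none
Why: Williamson etherification of the potassium alkoxide should proceed without touching the carbinol stereocentre.

Step 4
Reactants: 7 (S)-1-(2,4,6-triisopropylphenyl)ethyl allyl ether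
Product: 8 (S)-1-(2,4,6-triisopropylphenyl)ethyl (E)-prop-1-enyl ether
Conditions: [Ir(cod)(PMePh2)2]PF6 (2 mol %, activated with H2), THF, rt
Reagents that add atoms: none
Why: Cationic iridium hydride isomerisation of allyl ethers (1,3-hydrogen shift) should give the (E)-propenyl ether under kinetic control.

Step 5
Reactants: 4 3-methyl-2-vinylcyclohex-2-en-1-one; 8 (S)-1-(2,4,6-triisopropylphenyl)ethyl (E)-prop-1-enyl ether
Product: 9 (3R,4R,5R)-3α-[(S)-1-(2,4,6-triisopropylphenyl)ethoxy]-4β,5β-dimethyl-Δ1(10)-octalin-9-one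
Conditions: Yb(fod)3 (10 mol %; fod = 6,6,7,7,8,8,8-heptafluoro-2,2-dimethyloctane-3,5-dionate), CH2Cl2, 12 kbar, 25 °C
Reagents that add atoms: none
Why: Proposed new method: Ytterbium coordination to the C9 carbonyl lowers the LUMO of the cross-conjugated 2-acyl diene C2=C1–C10(C9=O)=C5, whose largest coefficient is on the enone β-carbon C5, while the enol ether HOMO is largest on the methyl-bearing carbon C4, so a concerted but asynchronous inverse-electron-demand [4+2] should form C4–C5 ahead of C2–C3 and leave the C1=C10 enone. The closest known reaction type is the inverse-demand Diels–Alder reaction of 2-acyl or 2-alkoxycarbonyl dienes and of 2-pyrones with alkyl enol ethers, including 1-arylethyl enol ethers, under lanthanide catalysis or high pressure; what is new is a 2-vinylcycloalkenone with a fully substituted diene terminus. Ring A (C1–C5, C10) is the only ring closed, by the intermolecular suprafacial cycloaddition itself. The trans relation of C3–O and C4–Me comes from the E geometry, the cis relation of the C4 and C5 methyls from the endo-alkoxy transition state (methyl exo, on the side of the inside C5 methyl), and the absolute sense from the (S)-1-arylethyl group, whose aryl ring blocks one face of the enol ether. The step needs regioselectivity (secured by the polarity match of C4 with C5), periselectivity over hetero-Diels–Alder closure through the carbonyl oxygen (that acetal-type adduct is reversible under the Lewis acid, the carbocycle is not) and endo selectivity (favoured by the compact transition state under pressure).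

Step 6
Reactants: 9 cycloadduct
Product: 11 3α-hydroxy-4β,5β-dimethyl-10αH-decalin-9-one (trans-fused), via dilithium enolate alkoxide 10 (not isolated)
Conditions: Li (6 equiv), t-BuOH (1 equiv), NH3(l)/THF, −78 to −33 °C; solid NH4Cl; then NaOMe (cat.), MeOH, rt
Reagents that add atoms: none
Why: Dissolving-metal reduction should turn the enone into its C9(10) enolate and cleave the benzylic C–O bond of the auxiliary, and protonation on the α face next to the angular methyl followed by base equilibration of the epimerisable C10 should give the trans-fused ketone.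

Step 7
Reactants: 11 3α-hydroxy-4β,5β-dimethyl-10αH-decalin-9-one
Product: 12 3α-(tert-butyldimethylsilyloxy)-4β,5β-dimethyl-10αH-decalin-9-one
Conditions: TBSCl, imidazole, DMF, rt
Reagents that add atoms: tert-butyldimethylsilyl chloride, CC(C)(C)[Si](C)(C)Cl
Why: Silylation of the equatorial secondary alcohol protects C3 through the enolate and organometallic steps.

Step 8
Reactants: 12 silyl ether ketone
Product: 14 3α-(tert-butyldimethylsilyloxy)-4β,5β-dimethyl-10αH-decal-7-en-9-one, via trimethylsilyl enol ether 13 (not isolated)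
Conditions: LDA, THF, −78 °C, TMSCl; then Pd(OAc)2 (1.1 equiv), MeCN, rt
Reagents that add atoms: none
Why: Kinetic deprotonation at the C8 methylene (not the C10 methine) and Saegusa–Ito oxidation of the silyl enol ether should give the 7-en-9-one.

Step 9
Reactants: 14 7-en-9-one; 15 isopropenylmagnesium bromide
Product: 17 3α-(tert-butyldimethylsilyloxy)-7α-isopropenyl-4β,5β-dimethyl-10αH-decal-8-en-9-yl trifluoromethanesulfonate, via bromomagnesium enolate 16 (not isolated)
Conditions: 15 (1.5 equiv), CuBr·SMe2 (20 mol %), THF, −78 °C; then N-(5-chloropyridin-2-yl)triflimide (Comins reagent), −78 °C to rt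
Reagents that add atoms: N-(5-chloropyridin-2-yl)-1,1,1-trifluoro-N-(trifluoromethylsulfonyl)methanesulfonamide, O=S(=O)(N(c1ccc(Cl)cn1)S(=O)(=O)C(F)(F)F)C(F)(F)F
Why: Copper-catalysed conjugate addition should deliver the isopropenyl group to C7 on the α face, away from the 1,3-related axial C5 methyl (equatorial product), and the regiodefined enolate is O-triflated in the same flask.

Step 10
Reactants: 17 enol triflate
Product: 19 3α-(tert-butyldimethylsilyloxy)-7α-isopropenyl-4β,5β-dimethyl-10αH-decalin-8-one, via morpholine enamine 18 (not isolated)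
Conditions: Pd(OAc)2 (10 mol %), PPh3 (25 mol %), norbornene (1 equiv), 4-(benzoyloxy)morpholine, i-PrOH, Cs2CO3, 1,4-dioxane, 100 °C; then 1 M HCl, THF, 0 °C
Reagents that add atoms: water, O
Why: Palladium/norbornene cooperative catalysis (Catellani-type α-amination of the alkenyl triflate with ipso hydride termination) should place nitrogen on C8 and hydrogen on C9, and hydrolysis of the enamine gives the 1,2-transposed C8 ketone with C7 in its equatorial, thermodynamically preferred configuration.

Step 11
Reactants: 19 C8 ketone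
Product: 21 9α-hydroxy-3α-(tert-butyldimethylsilyloxy)-7α-isopropenyl-4β,5β-dimethyl-10αH-decalin-8-one, via potassium enolate 20 (not isolated)
Conditions: KHMDS, THF, −78 °C; 2-(phenylsulfonyl)-3-phenyloxaziridine, −78 °C; aq NH4Cl
Reagents that add atoms: 2-(phenylsulfonyl)-3-phenyloxaziridine, O=S(=O)(c1ccccc1)N1OC1c1ccccc1
Why: Kinetic enolisation toward the C9 methylene and Davis hydroxylation should bring oxygen to the α face, opposite the 1,3-related axial C5 methyl, to give the equatorial 9α-alcohol.

Step 12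
Reactants: 21 α-hydroxy ketone; 22 (E)-3-methylpent-2-enoic acid
Product: 23 9α-[(E)-3-methylpent-2-enoyloxy]-3α-(tert-butyldimethylsilyloxy)-7α-isopropenyl-4β,5β-dimethyl-10αH-decalin-8-one
Conditions: DCC, DMAP (cat.), CH2Cl2, 0 °C to rt
Reagents that add atoms: none
Why: Steglich esterification acylates the C9 hydroxyl under near-neutral conditions that should not enolise the ketone.

Step 13
Reactants: 23 silyl ether ester
Product: 24 3α-hydroxy-9α-[(E)-3-methylpent-2-enoyloxy]-7α-isopropenyl-4β,5β-dimethyl-10αH-decalin-8-one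
Conditions: HF·pyridine, THF/pyridine, 0 °C to rt
Reagents that add atoms: none
Why: Buffered fluoride cleaves the silyl ether without base, so the α-acyloxy ketone and the isopropenyl group should stay untouched.

Step 14
Reactants: 24 C3 alcohol; 25 angelic acid
Product: 27 (3R,4R,5R,7S,9S,10R)-3-angeloyloxy-9-[(E)-3-methylpent-2-enoyloxy]eremophil-11-en-8-one (target), via mixed anhydride 26 (not isolated)
Conditions: 25, 2,4,6-trichlorobenzoyl chloride, Et3N, toluene, rt; then 24, 80 °C
Reagents that add atoms: none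
Why: Yamaguchi-type mixed anhydride esterification without DMAP should acylate the C3 alcohol while keeping the Z geometry of the angelate.

**Compound list**
1 | 3-methylcyclohex-2-en-1-one | CC1=CC(=O)CCC1 | starting material
2 | 2-iodo-3-methylcyclohex-2-en-1-one | CC1=C(I)C(=O)CCC1 | intermediate
3 | tributyl(vinyl)stannane | C=C[Sn](CCCC)(CCCC)CCCC | starting material
4 | 3-methyl-2-vinylcyclohex-2-en-1-one | CC1=C(C=C)C(=O)CCC1 | intermediate
5 | (S)-1-(2,4,6-triisopropylphenyl)ethanol | C[C@H](O)c1c(C(C)C)cc(C(C)C)cc1C(C)C | starting material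
6 | allyl bromide | C=CCBr | starting material
7 | (S)-1-(2,4,6-triisopropylphenyl)ethyl allyl ether | C[C@H](OCC=C)c1c(C(C)C)cc(C(C)C)cc1C(C)C | intermediate
8 | (S)-1-(2,4,6-triisopropylphenyl)ethyl (E)-prop-1-enyl ether | C[C@H](O/C=C/C)c1c(C(C)C)cc(C(C)C)cc1C(C)C | intermediate
9 | (3R,4R,5R)-3α-[(S)-1-(2,4,6-triisopropylphenyl)ethoxy]-4β,5β-dimethyl-Δ1(10)-octalin-9-one | O=C1CCC[C@]2(C)[C@@H](C)[C@H](O[C@@H](C)c3c(C(C)C)cc(C(C)C)cc3C(C)C)CC=C12 | intermediate
10 | dilithium C9(10)-enolate 3α-alkoxide | [Li]OC1=C2CC[C@@H](O[Li])[C@H](C)[C@@]2(C)CCC1 | intermediate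
11 | 3α-hydroxy-4β,5β-dimethyl-10αH-decalin-9-one | O=C1CCC[C@]2(C)[C@@H](C)[C@H](O)CC[C@@H]12 | intermediate
12 | 3α-(tert-butyldimethylsilyloxy)-4β,5β-dimethyl-10αH-decalin-9-one | O=C1CCC[C@]2(C)[C@@H](C)[C@H](O[Si](C)(C)C(C)(C)C)CC[C@@H]12 | intermediate
13 | C8(9) trimethylsilyl enol ether of 12 | C[Si](C)(C)OC1=CCC[C@]2(C)[C@@H](C)[C@H](O[Si](C)(C)C(C)(C)C)CC[C@@H]12 | intermediate
14 | 3α-(tert-butyldimethylsilyloxy)-4β,5β-dimethyl-10αH-decal-7-en-9-one | O=C1C=CC[C@]2(C)[C@@H](C)[C@H](O[Si](C)(C)C(C)(C)C)CC[C@@H]12 | intermediate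
15 | isopropenylmagnesium bromide | C=C(C)[Mg]Br | starting material
16 | bromomagnesium C8(9)-enolate, 7α-isopropenyl | C=C(C)[C@@H]1C[C@]2(C)[C@@H](C)[C@H](O[Si](C)(C)C(C)(C)C)CC[C@H]2C(O[Mg]Br)=C1 | intermediate
17 | 3α-(tert-butyldimethylsilyloxy)-7α-isopropenyl-4β,5β-dimethyl-10αH-decal-8-en-9-yl trifluoromethanesulfonate | C=C(C)[C@@H]1C[C@]2(C)[C@@H](C)[C@H](O[Si](C)(C)C(C)(C)C)CC[C@H]2C(OS(=O)(=O)C(F)(F)F)=C1 | intermediate
18 | 8-morpholino-Δ8 enamine | C=C(C)[C@@H]1C[C@]2(C)[C@@H](C)[C@H](O[Si](C)(C)C(C)(C)C)CC[C@H]2C=C1N3CCOCC3 | intermediate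
19 | 3α-(tert-butyldimethylsilyloxy)-7α-isopropenyl-4β,5β-dimethyl-10αH-decalin-8-one | C=C(C)[C@@H]1C[C@]2(C)[C@@H](C)[C@H](O[Si](C)(C)C(C)(C)C)CC[C@H]2CC1=O | intermediate
20 | potassium C8(9)-enolate of 19 | C=C(C)[C@@H]1C[C@]2(C)[C@@H](C)[C@H](O[Si](C)(C)C(C)(C)C)CC[C@H]2C=C1O[K] | intermediate
21 | 9α-hydroxy-3α-(tert-butyldimethylsilyloxy)-7α-isopropenyl-4β,5β-dimethyl-10αH-decalin-8-one | C=C(C)[C@@H]1C[C@]2(C)[C@@H](C)[C@H](O[Si](C)(C)C(C)(C)C)CC[C@H]2[C@H](O)C1=O | intermediate
22 | (E)-3-methylpent-2-enoic acid | CC/C(C)=C/C(=O)O | starting material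
23 | 9α-[(E)-3-methylpent-2-enoyloxy]-3α-(tert-butyldimethylsilyloxy)-7α-isopropenyl-4β,5β-dimethyl-10αH-decalin-8-one | C=C(C)[C@@H]1C[C@]2(C)[C@@H](C)[C@H](O[Si](C)(C)C(C)(C)C)CC[C@H]2[C@H](OC(=O)/C=C(\C)CC)C1=O | intermediate
24 | 3α-hydroxy-9α-[(E)-3-methylpent-2-enoyloxy]-7α-isopropenyl-4β,5β-dimethyl-10αH-decalin-8-one | C=C(C)[C@@H]1C[C@]2(C)[C@@H](C)[C@H](O)CC[C@H]2[C@H](OC(=O)/C=C(\C)CC)C1=O | intermediate
25 | angelic acid, (Z)-2-methylbut-2-enoic acid | C/C=C(/C)C(=O)O | starting material
26 | angelic 2,4,6-trichlorobenzoic anhydride | C/C=C(/C)C(=O)OC(=O)c1c(Cl)cc(Cl)cc1Cl | intermediate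
27 | (3R,4R,5R,7S,9S,10R)-3-angeloyloxy-9-[(E)-3-methylpent-2-enoyloxy]eremophil-11-en-8-one | C=C(C)[C@@H]1C[C@]2(C)[C@@H](C)[C@H](OC(=O)/C(C)=C\C)CC[C@H]2[C@H](OC(=O)/C=C(\C)CC)C1=O | target

Total steps: 14. Longest linear sequence: 12 (steps 1, 2, 5–14, or equally 3, 4, 5–14).

**Steps most likely to fail**

1. Step 5. The cycloaddition may be too slow at the fully substituted C5 terminus, may close through the carbonyl oxygen instead of C2, or the auxiliary may discriminate the faces poorly. The fallback uses known chemistry, sets out from 4 and comes back at 11. Ketone 4 is reduced with BH3·SMe2 and (R)-2-methyl-CBS-oxazaborolidine to (S)-3-methyl-2-vinylcyclohex-2-en-1-ol F1, which is silylated (TBSCl, imidazole) to its tert-butyldimethylsilyl ether F2. A normal-demand Diels–Alder reaction with B-[(E)-prop-1-enyl]-9-borabicyclo[3.3.1]nonane follows; alkenylboranes place boron meta to the substituted diene terminus and endo, and the dienophile should enter opposite the pseudoaxial C9 silyloxy group. This gives the 3α-boryl-9β-silyloxy-4β,5β-dimethyl-Δ1(10)-octalin F3. Oxidation with NaOH/H2O2 (retention) gives the 9β-silyloxy-Δ1(10)-octalin-3α-ol F4, TBAF gives the 4β,5β-dimethyl-Δ1(10)-octalin-3α,9β-diol F5, and MnO2 oxidises only the allylic C9 hydroxyl to 3α-hydroxy-4β,5β-dimethyl-Δ1(10)-octalin-9-one F6. Li/NH3 and NaOMe as in step 6 then give 11.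

2. Step 10. The triflate may be reduced directly before norbornene insertion, the hindered C8–H may not be palladated, or the isopropenyl group may enter Heck-type side reactions. The fallback is a classical sulfur-based 1,2-carbonyl transposition; it sets out from 14 and comes back at 19. The conjugate addition of step 9 is run as before, but enolate 16 is trapped with S-phenyl benzenethiosulfonate to give the 7α-isopropenyl-8β-phenylthio-9-ketone F7. NaBH4 reduces it from the α face to the 8β-phenylthio-9β-alcohol F8. Martin sulfurane dehydrates this by anti elimination (C8–H axial, C9–O axial) to the 8-phenylthio-Δ8 vinyl sulfide F9, and hydrolysis (TiCl4, aqueous MeCN) gives 19.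

3. Step 11. Deprotonation may occur at the doubly activated C7–H instead of C9, which would lead to hydroxylation at C7 or to conjugation of the isopropenyl group. The fallback takes the regiochemistry from the enamine; it sets out from 17 and comes back at 21. The palladium/norbornene amination of step 10 is worked up without water to isolate enamine 18. Oxidation with Pb(OAc)4 in CH2Cl2 and aqueous work-up should give the equatorial 9α-acetoxy-8-ketone F10, and K2CO3 (cat.) in MeOH at 0 °C gives 21.

Further compounds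
F1 | step 5 | (S)-3-methyl-2-vinylcyclohex-2-en-1-ol | O[C@H]1CCCC(C)=C1C=C
F2 | step 5 | (S)-tert-butyldimethyl[(3-methyl-2-vinylcyclohex-2-en-1-yl)oxy]silane | CC(C)(C)[Si](C)(C)O[C@H]1CCCC(C)=C1C=C
F3 | step 5 | 3α-(9-borabicyclo[3.3.1]nonan-9-yl)-9β-(tert-butyldimethylsilyloxy)-4β,5β-dimethyl-Δ1(10)-octalin | CC(C)(C)[Si](C)(C)O[C@H]1CCC[C@]2(C)[C@@H](C)[C@H](B3C4CCCC3CCC4)CC=C12
F4 | step 5 | 9β-(tert-butyldimethylsilyloxy)-4β,5β-dimethyl-Δ1(10)-octalin-3α-ol | CC(C)(C)[Si](C)(C)O[C@H]1CCC[C@]2(C)[C@@H](C)[C@H](O)CC=C12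
F5 | step 5 | 4β,5β-dimethyl-Δ1(10)-octalin-3α,9β-diol | O[C@H]1CCC[C@]2(C)[C@@H](C)[C@H](O)CC=C12
F6 | step 5 | 3α-hydroxy-4β,5β-dimethyl-Δ1(10)-octalin-9-one | O=C1CCC[C@]2(C)[C@@H](C)[C@H](O)CC=C12
F7 | step 10 | 3α-(tert-butyldimethylsilyloxy)-7α-isopropenyl-4β,5β-dimethyl-8β-phenylthio-10αH-decalin-9-one | C=C(C)[C@@H]1C[C@]2(C)[C@@H](C)[C@H](O[Si](C)(C)C(C)(C)C)CC[C@H]2C(=O)[C@H]1Sc3ccccc3
F8 | step 10 | 3α-(tert-butyldimethylsilyloxy)-7α-isopropenyl-4β,5β-dimethyl-8β-phenylthio-10αH-decalin-9β-ol | C=C(C)[C@@H]1C[C@]2(C)[C@@H](C)[C@H](O[Si](C)(C)C(C)(C)C)CC[C@H]2[C@@H](O)[C@H]1Sc3ccccc3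
F9 | step 10 | 3α-(tert-butyldimethylsilyloxy)-7α-isopropenyl-4β,5β-dimethyl-8-phenylthio-10αH-decal-8-ene | C=C(C)[C@@H]1C[C@]2(C)[C@@H](C)[C@H](O[Si](C)(C)C(C)(C)C)CC[C@H]2C=C1Sc3ccccc3
F10 | step 11 | 9α-acetoxy-3α-(tert-butyldimethylsilyloxy)-7α-isopropenyl-4β,5β-dimethyl-10αH-decalin-8-one | C=C(C)[C@@H]1C[C@]2(C)[C@@H](C)[C@H](O[Si](C)(C)C(C)(C)C)CC[C@H]2[C@H](OC(C)=O)C1=O
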